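Labdane numbering is used throughout (C19 = CH2O on C4, C20 = CH3 on C10, C17 = CH3 on C8).

**Plan**
1. Retrosynthesis: C7=C8–CH3 is traced back to a C8 ketone (via its Δ7 enol triflate), whose C8=C9 silyl enol ether is a [4+2] retron. Ring B is then cut at C5–C10 and C6–C7, and the open chain at C1–C10 (Negishi), C9–C11 (diketone alkylation) and C3–C4 (Ir-catalysed tert-(hydroxy)prenylation).
2. Enabling feature: the C19 oxygen on C4 and an axial substituent on C6 lie 1,3-diaxial across C5, on the face of the C10 methyl. A δ-sultone C19–O–SO2–C6=C5 can therefore be built on C4 as a temporary ring that activates C5=C6 and relays the C4 configuration to C5.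
3. Forward: two fragments are joined to an acyclic 2-silyloxy-triene, and one intramolecular Diels–Alder reaction closes ring A (C5–C10) and ring B (C5–C10 plus C6–C7) together. The sultone is then expelled (freeing C19–OH), and the C8 ketone becomes the Δ7 enol triflate and then C8–CH3.
4. Stereochemistry: C4 from the chiral Ir catalyst; C5 and C10 from the cycloaddition (C4 relayed through the sultone, trans ring fusion); C9 by equilibration next to the C8 ketone; C3 by equatorial hydride delivery to the 3-ketone; C13 from methyl hydrogen (R)-3-methylglutarate.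

Key step: step 12

Remark: the Ir-catalysed coupling is assumed to give the anti diol, (2R,3R) with the appropriate ligand enantiomer; this rests on the reported selectivity model and is not verified here. Only C4 is carried to the target, because C3 is reset in step 19.
Remark: compounds 1, 2, 7 and 10 are taken as commercial.

**Step 1**
Reactants: 1 3-(tert-butyldimethylsilyloxy)propan-1-ol; 2 2-methyl-2-vinyloxirane (racemic)
Product: 3 (2R,3R)-5-(tert-butyldimethylsilyloxy)-2-methyl-2-vinylpentane-1,3-diol
Conditions: cyclometalated π-allyl-Ir C,O-benzoate catalyst (Tol-BINAP, 5 mol%), K3PO4 (5 mol%), THF, 45–60 °C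
Reagents that add atoms: none
Why: Krische tert-(hydroxy)prenylation, in which the alcohol is dehydrogenated to the aldehyde and attacked by the (E)-σ-allyliridium species from the vinyl epoxide through a closed chair transition state, so the chiral catalyst sets the quaternary C4 and the C3 carbinol centre (anti).

**Step 2**
Reactants: 3 (2R,3R)-5-(tert-butyldimethylsilyloxy)-2-methyl-2-vinylpentane-1,3-diol
Product: 4 (2R,3R)-5-(tert-butyldimethylsilyloxy)-3-hydroxy-2-methyl-2-vinylpentyl ethenesulfonate
Conditions: ClCH2CH2SO2Cl (1.1 equiv), Et3N (2.5 equiv), CH2Cl2, −20 to 0 °C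
Reagents that add atoms: 2-chloroethanesulfonyl chloride, ClCCS(Cl)(=O)=O
Why: sulfonylation with in-situ dehydrochlorination to the vinylsulfonate; the primary hydroxyl should react before the secondary one flanked by the quaternary carbon.

**Step 3**
Reactants: 4 (2R,3R)-5-(tert-butyldimethylsilyloxy)-3-hydroxy-2-methyl-2-vinylpentyl ethenesulfonate
Product: 5 (2R,3R)-3,5-bis(tert-butyldimethylsilyloxy)-2-methyl-2-vinylpentyl ethenesulfonate
Conditions: TBSOTf, 2,6-lutidine, CH2Cl2, 0 °C
Reagents that add atoms: tert-butyldimethylsilyl triflate, CC(C)(C)[Si](C)(C)OS(=O)(=O)C(F)(F)F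
Why: silylation of the hindered secondary alcohol with a silyl triflate and a non-nucleophilic base that does not add to the vinylsulfonate.

**Step 4**
Reactants: 5 (2R,3R)-3,5-bis(tert-butyldimethylsilyloxy)-2-methyl-2-vinylpentyl ethenesulfonate
Product: 6 (2R,3R)-5-bromo-3-(tert-butyldimethylsilyloxy)-2-methyl-2-vinylpentyl ethenesulfonate
Conditions: Ph3PBr2, CH2Cl2, 0 °C to rt
Reagents that add atoms: dibromotriphenylphosphorane, BrP(Br)(c1ccccc1)(c1ccccc1)c1ccccc1
Why: direct conversion of a primary silyl ether into the bromide through an alkoxyphosphonium salt (SN2); the secondary silyl ether next to the quaternary carbon cannot be displaced.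

**Step 5**
Reactants: 7 (R)-5-methoxy-3-methyl-5-oxopentanoic acid
Product: 8 methyl (R)-5-hydroxy-3-methylpentanoate
Conditions: BH3·SMe2, THF, 0 °C to rt
Reagents that add atoms: none
Why: chemoselective borane reduction of a carboxylic acid in the presence of an ester; the stereocentre is untouched.

**Step 6**
Reactants: 8 methyl (R)-5-hydroxy-3-methylpentanoate
Product: 9 methyl (S)-5-iodo-3-methylpentanoate
Conditions: I2, PPh3, imidazole, CH2Cl2, 0 °C
Reagents that add atoms: iodine, II
Why: Appel-type iodination of a primary alcohol (the descriptor changes only through CIP priorities).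

**Step 7**
Reactants: 9 methyl (S)-5-iodo-3-methylpentanoate; 10 pentane-2,4-dione
Product: 11 methyl (R)-6-acetyl-3-methyl-7-oxooctanoate
Conditions: K2CO3, acetone, reflux
Reagents that add atoms: none
Why: C-alkylation of the acetylacetone enolate with a primary iodide; the two identical acetyl groups make the later enolisation regiochemically unambiguous.

**Step 8**
Reactants: 11 methyl (R)-6-acetyl-3-methyl-7-oxooctanoate
Product: 12 methyl (3R,6E)-6-acetyl-3-methyl-7-(trifluoromethylsulfonyloxy)oct-6-enoate
Conditions: Tf2O, DBU, CH2Cl2, −78 to 0 °C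
Reagents that add atoms: triflic anhydride, O=S(=O)(OS(=O)(=O)C(F)(F)F)C(F)(F)F
Why: O-triflation of the 1,3-diketone under non-chelating conditions proceeds through the extended, dipole-minimised enolate and should give the (E)-enol triflate (OTf trans to acetyl), as is known for 1,3-dicarbonyl compounds with amidine bases.

**Step 9**
Reactants: 6 (2R,3R)-5-bromo-3-(tert-butyldimethylsilyloxy)-2-methyl-2-vinylpentyl ethenesulfonate; 12 methyl (3R,6E)-6-acetyl-3-methyl-7-(trifluoromethylsulfonyloxy)oct-6-enoate
Product: 14 methyl (3R,6E,10R,11R)-6-acetyl-10-(tert-butyldimethylsilyloxy)-11-(ethenesulfonyloxymethyl)-3,7,11-trimethyltrideca-6,12-dienoate, via alkylzinc bromide 13 (not isolated)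
Conditions: Zn dust, LiCl, THF, 50 °C; then 12, Pd(dppf)Cl2 (5 mol%), THF/NMP, 25–40 °C
Reagents that add atoms: none
Why: zinc insertion into the primary bromide followed by Negishi coupling with the enol triflate, which proceeds with retention of alkene geometry and so places C1 trans and the C20 methyl cis to the acetyl group.

**Step 10**
Reactants: 14 methyl (3R,6E,10R,11R)-6-acetyl-10-(tert-butyldimethylsilyloxy)-11-(ethenesulfonyloxymethyl)-3,7,11-trimethyltrideca-6,12-dienoate
Product: 15 methyl (3R,6E,10R)-6-acetyl-10-(tert-butyldimethylsilyloxy)-3,7-dimethyl-10-[(5R)-5-methyl-2,2-dioxo-5,6-dihydro-1,2-oxathiin-5-yl]dec-6-enoate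
Conditions: Grubbs II (5–10 mol%), toluene, 80 °C
Reagents that add atoms: none
Why: ring-closing metathesis of the vinylsulfonate with the vinyl group on C4 gives the six-membered α,β-unsaturated sultone; the tetrasubstituted enone alkene is inert to the Ru carbene.

**Step 11**
Reactants: 15 sultone enone (as named in step 10)
Product: 16 2-silyloxydiene of 15 (C7H2=C8(OTBS)–C9(side chain)=C10(CH3)–C1; 6E retained)
Conditions: TBSOTf, Et3N, CH2Cl2, −78 to 0 °C
Reagents that add atoms: tert-butyldimethylsilyl triflate, CC(C)(C)[Si](C)(C)OS(=O)(=O)C(F)(F)F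
Why: soft enolisation of the methyl ketone at the α′-methyl group gives the cross-conjugated 2-silyloxydiene without strong base, so the sultone and the ester are left alone.

**Step 12**
Reactants: 16 2-silyloxydiene of 15
Product: 17 tricyclic cycloadduct (trans-decalin with C8(OTBS)=C9 enol ether and a C19–O–SO2–C6 sultone bridge; C20, C19 and C6–S on one face, H5 on the other; 3-OTBS equatorial)
Conditions: toluene (0.01 M), BHT, 2,6-di-tert-butylpyridine (cat.), 140 °C, sealed tube
Reagents that add atoms: none
Why: Thermal intramolecular Diels–Alder reaction of a 1,7,9-decatriene: the 2-silyloxydiene C7=C8–C9=C10 adds suprafacially to the sultone double bond C5=C6 in one concerted, asynchronous step that forms C5–C10 and C6–C7. The closest known reactions are intramolecular Diels–Alder reactions of vinylsulfonates and vinyl sulfones with tethered dienes, and those of 2-silyloxydienes that set an angular methyl group. Ring A closes as a six-membered carbocycle through the C1–C4 tether by C5–C10 bond formation in a chair-like arrangement (C3–OTBS equatorial), and ring B is the cyclohexene formed by the [4+2] itself, fused to the sultone at C5–C6. C5 is set by C4, because the diene hangs from C4 and can reach C5 only on the sultone face that carries C3, which places H5 cis to the C4 methyl and C19 cis to the C10 methyl; C10 is set by the (E)-geometry of C9=C10 (C1 outside, CH3 inside) in the trans-fusion transition state, and C6 follows from the cis ring alkene. The step needs trans over cis ring fusion, which the C9 side chain (it eclipses C1 in the cis-fusion transition state) and the exo position of the sulfonyl group should secure. The inside methyl on C10 and the neopentyl C5 slow the reaction, hence the temperature.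

**Step 13**
Reactants: 17 tricyclic cycloadduct
Product: 20 enone alcohol (17-nor-labd-6-en-8-one with free C19–OH; 3-OTBS; methyl ester), via β-sulfonyl ketone 18 (not isolated), via hydrogen sulfite ester 19 (not isolated)
Conditions: 1 M HCl, THF, rt; then DBU, CH2Cl2, rt; aq. NH4Cl work-up
Reagents that add atoms: none
Why: acid cleaves the silyl enol ether to the C8 ketone (C9 settles with the side chain equatorial), and DBU then effects E1cB elimination across C6–C7 with the axial C6–S bond as leaving group (retro-sulfa-Michael of a β-sulfonyl ketone); the ring-opened sulfite half ester loses SO2 on work-up and frees C19–OH.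

**Step 14**
Reactants: 20 enone alcohol
Product: 21 enone acetate (C19–OAc)
Conditions: Ac2O, pyridine, DMAP (cat.), CH2Cl2, 0 °C to rt
Reagents that add atoms: acetic anhydride, CC(=O)OC(C)=O
Why: acetylation of the only free hydroxyl installs the target's acetate and prevents oxa-Michael addition of O19 to C6.

**Step 15**
Reactants: 21 enone acetate
Product: 23 Δ7 enol triflate (C8–OTf), via lithium enolate 22 (not isolated)
Conditions: L-Selectride, THF, −78 °C; then PhNTf2, −78 to 0 °C
Reagents that add atoms: N-phenylbis(trifluoromethanesulfonimide), O=S(=O)(N(c1ccccc1)S(=O)(=O)C(F)(F)F)C(F)(F)F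
Why: conjugate reduction of a β-unsubstituted cyclohexenone by a bulky borohydride (the hindered C8 carbonyl disfavours 1,2-attack) gives the regiodefined C7=C8 enolate, which is trapped on oxygen.

**Step 16**
Reactants: 23 Δ7 enol triflate
Product: 24 methyl (3R,4R,5S,9R,10S,13R)-19-acetoxy-3-(tert-butyldimethylsilyloxy)labd-7-en-15-oate
Conditions: MeZnCl, Pd(PPh3)4 (5 mol%), THF, 50 °C
Reagents that add atoms: methylzinc chloride, C[Zn]Cl
Why: Negishi methylation of the enol triflate fixes the C7=C8 position of the trisubstituted alkene and tolerates ester, acetate and silyl ether.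

**Step 17**
Reactants: 24 methyl 19-acetoxy-3-(tert-butyldimethylsilyloxy)labd-7-en-15-oate
Product: 25 methyl (3R,4R,5S,9R,10S,13R)-19-acetoxy-3-hydroxylabd-7-en-15-oate (3-OH equatorial)
Conditions: HF·pyridine, THF/pyridine, 0 °C to rt
Reagents that add atoms: none
Why: fluoride desilylation under weakly acidic conditions, which spare the acetate, the ester and the Δ7 alkene and do not promote acyl migration.

**Step 18**
Reactants: 25 methyl 19-acetoxy-3-hydroxylabd-7-en-15-oate (3R)
Product: 26 methyl (4R,5S,9R,10S,13R)-19-acetoxy-3-oxolabd-7-en-15-oate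
Conditions: Dess–Martin periodinane, NaHCO3, CH2Cl2, rt
Reagents that add atoms: none
Why: mild oxidation of the secondary alcohol; the β-acetoxy ketone cannot eliminate because C4 is quaternary.

**Step 19**
Reactants: 26 methyl 19-acetoxy-3-oxolabd-7-en-15-oate
Product: 27 methyl (3S,4R,5S,9R,10S,13R)-19-acetoxy-3-hydroxylabd-7-en-15-oate (3-OH axial)
Conditions: L-Selectride, THF, −78 °C
Reagents that add atoms: none
Why: the bulky hydride attacks the 4,4-disubstituted 3-ketone from the equatorial direction, as in 3-oxo triterpenoids, and gives the axial alcohol trans to C19 (substrate control); ester and acetate survive at −78 °C.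

**Step 20**
Reactants: 27 methyl 19-acetoxy-3-hydroxylabd-7-en-15-oate (3S)
Product: 28 (3S,4R,5S,9R,10S,13R)-19-acetoxy-3-hydroxylabd-7-en-15-oic acid (target)
Conditions: LiI, EtOAc, reflux; 1 M HCl work-up
Reagents that add atoms: none
Why: iodide cleaves the methyl ester by SN2 at the O-methyl carbon, a pathway closed to the neopentyl acetate, so the acid is released with the C19 acetate intact.

**Compound list**
1 | 3-(tert-butyldimethylsilyloxy)propan-1-ol | OCCCO[Si](C)(C)C(C)(C)C | starting material
2 | 2-methyl-2-vinyloxirane (racemic) | CC1(C=C)CO1 | starting material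
3 | (2R,3R)-5-(tert-butyldimethylsilyloxy)-2-methyl-2-vinylpentane-1,3-diol | OC[C@@](C)(C=C)[C@H](O)CCO[Si](C)(C)C(C)(C)C | intermediate
4 | (2R,3R)-5-(tert-butyldimethylsilyloxy)-3-hydroxy-2-methyl-2-vinylpentyl ethenesulfonate | C=CS(=O)(=O)OC[C@@](C)(C=C)[C@H](O)CCO[Si](C)(C)C(C)(C)C | intermediate
5 | (2R,3R)-3,5-bis(tert-butyldimethylsilyloxy)-2-methyl-2-vinylpentyl ethenesulfonate | C=CS(=O)(=O)OC[C@@](C)(C=C)[C@H](O[Si](C)(C)C(C)(C)C)CCO[Si](C)(C)C(C)(C)C | intermediate
6 | (2R,3R)-5-bromo-3-(tert-butyldimethylsilyloxy)-2-methyl-2-vinylpentyl ethenesulfonate | C=CS(=O)(=O)OC[C@@](C)(C=C)[C@H](O[Si](C)(C)C(C)(C)C)CCBr | intermediate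
7 | (R)-5-methoxy-3-methyl-5-oxopentanoic acid | OC(=O)C[C@@H](C)CC(=O)OC | starting material
8 | methyl (R)-5-hydroxy-3-methylpentanoate | OCC[C@@H](C)CC(=O)OC | intermediate
9 | methyl (S)-5-iodo-3-methylpentanoate | ICC[C@@H](C)CC(=O)OC | intermediate
10 | pentane-2,4-dione | CC(=O)CC(C)=O | starting material
11 | methyl (R)-6-acetyl-3-methyl-7-oxooctanoate | CC(=O)C(CC[C@@H](C)CC(=O)OC)C(C)=O | intermediate
12 | methyl (3R,6E)-6-acetyl-3-methyl-7-(trifluoromethylsulfonyloxy)oct-6-enoate | CC(=O)/C(CC[C@@H](C)CC(=O)OC)=C(\C)OS(=O)(=O)C(F)(F)F | intermediate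
13 | alkylzinc bromide from 6 | C=CS(=O)(=O)OC[C@@](C)(C=C)[C@H](O[Si](C)(C)C(C)(C)C)CC[Zn]Br | intermediate
14 | methyl (3R,6E,10R,11R)-6-acetyl-10-(tert-butyldimethylsilyloxy)-11-(ethenesulfonyloxymethyl)-3,7,11-trimethyltrideca-6,12-dienoate | C=CS(=O)(=O)OC[C@@](C)(C=C)[C@H](O[Si](C)(C)C(C)(C)C)CC/C(C)=C(\CC[C@@H](C)CC(=O)OC)C(C)=O | intermediate
15 | methyl (3R,6E,10R)-6-acetyl-10-(tert-butyldimethylsilyloxy)-3,7-dimethyl-10-[(5R)-5-methyl-2,2-dioxo-5,6-dihydro-1,2-oxathiin-5-yl]dec-6-enoate | O=S1(=O)OC[C@@](C)(C=C1)[C@H](O[Si](C)(C)C(C)(C)C)CC/C(C)=C(\CC[C@@H](C)CC(=O)OC)C(C)=O | intermediate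
16 | 2-silyloxydiene of 15 | O=S1(=O)OC[C@@](C)(C=C1)[C@H](O[Si](C)(C)C(C)(C)C)CC/C(C)=C(\CC[C@@H](C)CC(=O)OC)C(=C)O[Si](C)(C)C(C)(C)C | intermediate
17 | tricyclic cycloadduct (silyl enol ether, sultone bridge) | O=S1(=O)OC[C@@]2(C)[C@H]3[C@@H]1CC(O[Si](C)(C)C(C)(C)C)=C(CC[C@@H](C)CC(=O)OC)[C@]3(C)CC[C@H]2O[Si](C)(C)C(C)(C)C | intermediate
18 | β-sulfonyl ketone (C8=O, sultone intact) | O=S1(=O)OC[C@@]2(C)[C@H]3[C@@H]1CC(=O)[C@@H](CC[C@@H](C)CC(=O)OC)[C@]3(C)CC[C@H]2O[Si](C)(C)C(C)(C)C | intermediate
19 | hydrogen sulfite ester of 20 | OS(=O)OC[C@@]1(C)[C@H]2C=CC(=O)[C@@H](CC[C@@H](C)CC(=O)OC)[C@]2(C)CC[C@H]1O[Si](C)(C)C(C)(C)C | intermediate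
20 | enone alcohol (17-nor-labd-6-en-8-one, C19–OH) | OC[C@@]1(C)[C@H]2C=CC(=O)[C@@H](CC[C@@H](C)CC(=O)OC)[C@]2(C)CC[C@H]1O[Si](C)(C)C(C)(C)C | intermediate
21 | enone acetate | CC(=O)OC[C@@]1(C)[C@H]2C=CC(=O)[C@@H](CC[C@@H](C)CC(=O)OC)[C@]2(C)CC[C@H]1O[Si](C)(C)C(C)(C)C | intermediate
22 | lithium Δ7 enolate | [Li+].CC(=O)OC[C@@]1(C)[C@H]2CC=C([O-])[C@@H](CC[C@@H](C)CC(=O)OC)[C@]2(C)CC[C@H]1O[Si](C)(C)C(C)(C)C | intermediate
23 | Δ7 enol triflate | CC(=O)OC[C@@]1(C)[C@H]2CC=C(OS(=O)(=O)C(F)(F)F)[C@@H](CC[C@@H](C)CC(=O)OC)[C@]2(C)CC[C@H]1O[Si](C)(C)C(C)(C)C | intermediate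
24 | methyl (3R,4R,5S,9R,10S,13R)-19-acetoxy-3-(tert-butyldimethylsilyloxy)labd-7-en-15-oate | CC(=O)OC[C@@]1(C)[C@H]2CC=C(C)[C@@H](CC[C@@H](C)CC(=O)OC)[C@]2(C)CC[C@H]1O[Si](C)(C)C(C)(C)C | intermediate
25 | methyl (3R,4R,5S,9R,10S,13R)-19-acetoxy-3-hydroxylabd-7-en-15-oate | CC(=O)OC[C@@]1(C)[C@H]2CC=C(C)[C@@H](CC[C@@H](C)CC(=O)OC)[C@]2(C)CC[C@H]1O | intermediate
26 | methyl (4R,5S,9R,10S,13R)-19-acetoxy-3-oxolabd-7-en-15-oate | CC(=O)OC[C@@]1(C)[C@H]2CC=C(C)[C@@H](CC[C@@H](C)CC(=O)OC)[C@]2(C)CCC1=O | intermediate
27 | methyl (3S,4R,5S,9R,10S,13R)-19-acetoxy-3-hydroxylabd-7-en-15-oate | CC(=O)OC[C@@]1(C)[C@H]2CC=C(C)[C@@H](CC[C@@H](C)CC(=O)OC)[C@]2(C)CC[C@@H]1O | intermediate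
28 | (3S,4R,5S,9R,10S,13R)-19-acetoxy-3-hydroxylabd-7-en-15-oic acid (CNP0218903.1) | CC(=O)OC[C@@]1(C)[C@H]2CC=C(C)[C@@H](CC[C@@H](C)CC(=O)O)[C@]2(C)CC[C@@H]1O | target

**Step count and risks**
Total step count: 20. Longest linear sequence: 16 (steps 1–4 and 9–20).

Steps most likely to fail:

- Step 12. The cycloaddition may be too slow, because the new C5–C10 bond joins a neopentyl carbon to a fully substituted diene terminus that carries an inside methyl group, and the silyl enol ether may be lost thermally before ring closure. The fallback changes the way the diene is activated and sets out from 15. Condensation of enone 15 with pyrrolidine (molecular sieves) should give the 2-(pyrrolidin-1-yl)diene F1, a more electron-rich diene formed under neutral conditions. It should close at lower temperature, by the same intramolecular [4+2], to the enamine cycloadduct F2. Hydrolysis with aqueous acetic acid then gives ketone 18, where the route is rejoined (DBU as in step 13).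
- Step 15. Hydride may add 1,2 to the enone in competition with 1,4-addition, or the boron-bound enolate may be triflated incompletely. The fallback separates reduction and enolisation and sets out from 21. Hydrogenation of its only C=C bond (H2, Pd/C, EtOAc) should give the saturated C8 ketone F3. Kinetic deprotonation at the C7 methylene (KHMDS, THF, −78 °C) and trapping with PhNTf2 then gives 23.
- Step 20. Demethylation of an unactivated methyl ester by iodide may be slow, and the temperature needed may cause loss or migration of the acetate. The fallback sets out from 27. LiOH (THF/MeOH/H2O) hydrolyses both esters to the 3,19-dihydroxy acid F4. Selective acetylation of the primary C19 hydroxyl (Ac2O, pyridine, 0 °C; the axial C3–OH next to the quaternary C4 is hindered, and any mixed anhydride is hydrolysed on work-up) then gives 28.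

**Further compounds**
F1 | step 12 | 2-(pyrrolidin-1-yl)diene from 15 | O=S1(=O)OC[C@@](C)(C=C1)[C@H](O[Si](C)(C)C(C)(C)C)CC/C(C)=C(\CC[C@@H](C)CC(=O)OC)C(=C)N1CCCC1
F2 | step 12 | enamine cycloadduct | O=S1(=O)OC[C@@]2(C)[C@H]3[C@@H]1CC(N1CCCC1)=C(CC[C@@H](C)CC(=O)OC)[C@]3(C)CC[C@H]2O[Si](C)(C)C(C)(C)C
F3 | step 15 | saturated C8 ketone (17-nor-8-oxolabdane, C19–OAc, 3-OTBS) | CC(=O)OC[C@@]1(C)[C@H]2CCC(=O)[C@@H](CC[C@@H](C)CC(=O)OC)[C@]2(C)CC[C@H]1O[Si](C)(C)C(C)(C)C
F4 | step 20 | (3S,4R,5S,9R,10S,13R)-3,19-dihydroxylabd-7-en-15-oic acid | OC[C@@]1(C)[C@H]2CC=C(C)[C@@H](CC[C@@H](C)CC(=O)O)[C@]2(C)CC[C@@H]1O
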